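**Plan**

1. Retrosynthesis (chain numbered from the CH2OH carbon, C1): the O–benzyl bond of a protected form is cut first, then the C1–H and C2–H bonds (enamide hydrogenation), then C1–C2 (one-carbon formamide acetal unit), C3–C4 (acyl substitution on an N-acetylglycine amide) and the two furan–alkyl bonds.
2. Forward: the furan, the only ring, arises first by reduction and aromatisation of 2,3-dimethylmaleic anhydride. Two lithiation–alkylations add propyl and 10-bromodecyl, the Grignard reagent acylates N-acetylglycine N-methoxy-N-methylamide, and C1 is added as a dimethylaminomethylene group, hydrolysed to the enol and O-benzylated.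
3. Enabling feature: the single stereocentre C2 carries the acetamido nitrogen and lies between the C3 ketone and the oxygen-bearing C1. It is therefore the saturated form of a 2-acetamido-1-benzyloxy-1-en-3-one, whose N-acetyl oxygen and C1=C2 bond chelate rhodium.
4. Stereochemistry: C2 is set (S) by [Rh(cod)((S,S)-Et-DuPhos)]BF4 hydrogenation of the E/Z enol ether mixture and is kept by neutral hydrogenolysis of the benzyl ether.

Key step: step 10

Assumption: the (S,S)-ligand is taken to give (S)-C2, as it gives L-amino acids from 2-acetamidoacrylates; if the sense proves opposite, the (R,R)-ligand is used in the same step.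

**Step 1**
Reactants: 1 2,3-dimethylmaleic anhydride
Product: 2 3,4-dimethylfuran-2(5H)-one
Conditions: NaBH4, THF, 0 °C to rt; then 2 M HCl
Reagents that add atoms: none
Why: Hydride reduction of one carbonyl of the symmetric cyclic anhydride and lactonisation on acidification is the standard anhydride-to-lactone reduction, and the symmetry of 1 removes any regiochemical question.

**Step 2**
Reactants: 2 3,4-dimethylfuran-2(5H)-one
Product: 4 3,4-dimethylfuran, via 3,4-dimethyl-2,5-dihydrofuran-2-ol 3 (not isolated)
Conditions: i-Bu2AlH, Et2O, −78 °C; then 1 M HCl, 0 °C; careful distillation (volatile product, may be used as a dried, titrated solution)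
Reagents that add atoms: none
Why: Partial reduction of the butenolide stops at the lactol, which loses water under the acidic work-up and aromatises (butenolide-to-furan reduction).

**Step 3**
Reactants: 4 3,4-dimethylfuran; 5 1-iodopropane
Product: 7 3,4-dimethyl-2-propylfuran, via (3,4-dimethylfuran-2-yl)lithium 6 (not isolated)
Conditions: n-BuLi (1 equiv), THF, 0 °C to rt; then 5, −78 °C to rt
Reagents that add atoms: none
Why: Furans are lithiated by n-BuLi at a free position next to oxygen and the 2-furyllithium is alkylated by the primary iodide (SN2), one equivalent of base leaving the second alpha position untouched.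

**Step 4**
Reactants: 7 3,4-dimethyl-2-propylfuran; 8 1,10-dibromodecane
Product: 10 2-(10-bromodecyl)-3,4-dimethyl-5-propylfuran, via (3,4-dimethyl-5-propylfuran-2-yl)lithium 9 (not isolated)
Conditions: n-BuLi, THF, 0 °C to rt; then cannulated into 8 (4 equiv), THF, −78 °C to rt; excess 8 removed by distillation
Reagents that add atoms: none
Why: The only remaining ring C–H is lithiated, and inverse addition to an excess of the dibromide should favour monoalkylation (SN2) over the bis-furyl by-product.

**Step 5**
Reactants: 11 N-acetylglycine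
Product: 13 2-acetamido-N-methoxy-N-methylacetamide, via acyl imidazole 12 (not isolated)
Conditions: 1,1'-carbonyldiimidazole, THF, rt; then MeNH(OMe)·HCl, rt; non-aqueous work-up
Reagents that add atoms: N,O-dimethylhydroxylamine hydrochloride, CNOC.Cl
Why: Carboxyl activation as the acyl imidazole and aminolysis by N,O-dimethylhydroxylamine is a standard Weinreb amide synthesis, and glycine has no stereocentre to lose.

**Step 6**
Reactants: 10 2-(10-bromodecyl)-3,4-dimethyl-5-propylfuran; 13 2-acetamido-N-methoxy-N-methylacetamide
Product: 16 N-[12-(3,4-dimethyl-5-propylfuran-2-yl)-2-oxododecyl]acetamide, via alkylmagnesium bromide 14 (not isolated), via N-chloromagnesio amide 15 (not isolated)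
Conditions: 10, Mg, THF, 40 °C; separately 13, i-PrMgCl (1 equiv), THF, −20 °C; combined, 0 °C to rt; aq. NH4Cl
Reagents that add atoms: none
Why: Weinreb ketone synthesis, in which the amide N–H is removed beforehand with i-PrMgCl so that one equivalent of the primary Grignard reagent adds to the N-methoxy-N-methylamide and the magnesium chelate releases the ketone only on work-up, preventing over-addition.

**Step 7**
Reactants: 16 N-[12-(3,4-dimethyl-5-propylfuran-2-yl)-2-oxododecyl]acetamide
Product: 17 N-[1-(dimethylamino)-13-(3,4-dimethyl-5-propylfuran-2-yl)-3-oxotridec-1-en-2-yl]acetamide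
Conditions: Me2NCH(OMe)2 (3 equiv), toluene, 85 °C
Reagents that add atoms: N,N-dimethylformamide dimethyl acetal, COC(OC)N(C)C
Why: Formamide acetal condensation (enaminone formation) should take place at the methylene flanked by the ketone and the acetamido nitrogen, the more acidic C–H position, because unactivated dialkyl ketone methylenes such as C4 react only sluggishly with this mild reagent.

**Step 8**
Reactants: 17 N-[1-(dimethylamino)-13-(3,4-dimethyl-5-propylfuran-2-yl)-3-oxotridec-1-en-2-yl]acetamide
Product: 18 N-[13-(3,4-dimethyl-5-propylfuran-2-yl)-1-hydroxy-3-oxotridec-1-en-2-yl]acetamide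
Conditions: 1 M HCl (aq), THF, 0 °C to rt; used crude
Reagents that add atoms: water, O
Why: Acid hydrolysis of the vinylogous amide (C-protonation, addition of water, loss of dimethylamine) gives the hydrogen-bonded enol of the 2-acetamido-3-oxo aldehyde, and cold dilute acid should leave the tetraalkylfuran intact.

**Step 9**
Reactants: 18 N-[13-(3,4-dimethyl-5-propylfuran-2-yl)-1-hydroxy-3-oxotridec-1-en-2-yl]acetamide; 19 benzyl alcohol
Product: 20 N-[1-(benzyloxy)-13-(3,4-dimethyl-5-propylfuran-2-yl)-3-oxotridec-1-en-2-yl]acetamide (E/Z mixture)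
Conditions: PPh3, DIAD, THF, 0 °C to rt
Reagents that add atoms: none
Why: Mitsunobu reaction of a vinylogous acid, in which the acidic enol is deprotonated and its unhindered C1 oxygen attacks the benzyloxyphosphonium ion, O-alkylation being preferred over attack by the fully substituted C2; the geometric mixture is carried on as such.

**Step 10**
Reactants: 20 N-[1-(benzyloxy)-13-(3,4-dimethyl-5-propylfuran-2-yl)-3-oxotridec-1-en-2-yl]acetamide (E/Z mixture)
Product: 21 N-[(2S)-1-(benzyloxy)-13-(3,4-dimethyl-5-propylfuran-2-yl)-3-oxotridecan-2-yl]acetamide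
Conditions: [Rh(cod)((S,S)-Et-DuPhos)]BF4 (2 mol%), H2 (5 bar), degassed CH2Cl2, 25 °C
Reagents that add atoms: none
Why: The acetamide oxygen and the C1=C2 bond chelate the cationic rhodium (monovalent rhodium), H2 adds oxidatively, hydride migrates to C1 to leave a C2–Rh alkyl held in a five-membered amide chelate, and reductive elimination forms the C2–H bond. The closest known reaction type is the rhodium–bisphosphine asymmetric hydrogenation of alpha-acylamino enones (dehydroamino ketones) and of beta-oxy-alpha-acetamidoacrylates, so this is enamide hydrogenation applied to a new member of that class. No ring is closed and no skeletal bond is formed. The new C2 stereocentre is set by the twofold-symmetric (S,S)-Et-DuPhos ligand acting through the amide chelate (catalyst control), and (S) is expected by analogy with L-amino acid formation. The step needs the same enantioface at C2 from both geometric isomers, which the common chelate and the small influence of the C1 substituent with this ligand should secure, so the mixture is used unseparated. It also needs chemoselectivity, which the substrate provides: only the enamide alkene can chelate, the tetraalkylfuran, ketone and benzyl ether are inert to this catalyst, and the neutral aprotic medium keeps the new alpha-acetamido ketone from enolising.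

**Step 11**
Reactants: 21 N-[(2S)-1-(benzyloxy)-13-(3,4-dimethyl-5-propylfuran-2-yl)-3-oxotridecan-2-yl]acetamide
Product: 22 N-[(2S)-13-(3,4-dimethyl-5-propylfuran-2-yl)-1-hydroxy-3-oxotridecan-2-yl]acetamide
Conditions: H2 (1 atm), Pd(OH)2 on carbon, EtOAc, rt; stopped at one equivalent of H2
Reagents that add atoms: none
Why: Hydrogenolysis of the benzyl ether in a neutral aprotic solvent frees the primary alcohol without enolising the alpha-acetamido ketone, so C2 stays (S), and the tetrasubstituted furan should be reduced far more slowly than the benzylic C–O bond is cleaved.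

**Compound list**

1 | 2,3-dimethylmaleic anhydride | CC1=C(C)C(=O)OC1=O | starting material
2 | 3,4-dimethylfuran-2(5H)-one | CC1=C(C)C(=O)OC1 | intermediate
3 | 3,4-dimethyl-2,5-dihydrofuran-2-ol (racemic lactol) | CC1=C(C)C(O)OC1 | intermediate
4 | 3,4-dimethylfuran | Cc1cocc1C | intermediate
5 | 1-iodopropane | CCCI | starting material
6 | (3,4-dimethylfuran-2-yl)lithium | [Li]c1occ(C)c1C | intermediate
7 | 3,4-dimethyl-2-propylfuran | CCCc1occ(C)c1C | intermediate
8 | 1,10-dibromodecane | BrCCCCCCCCCCBr | starting material
9 | (3,4-dimethyl-5-propylfuran-2-yl)lithium | [Li]c1oc(CCC)c(C)c1C | intermediate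
10 | 2-(10-bromodecyl)-3,4-dimethyl-5-propylfuran | CCCc1oc(CCCCCCCCCCBr)c(C)c1C | intermediate
11 | N-acetylglycine | CC(=O)NCC(=O)O | starting material
12 | N-[2-(1H-imidazol-1-yl)-2-oxoethyl]acetamide (acyl imidazole) | CC(=O)NCC(=O)n1ccnc1 | intermediate
13 | 2-acetamido-N-methoxy-N-methylacetamide | CC(=O)NCC(=O)N(C)OC | intermediate
14 | [10-(3,4-dimethyl-5-propylfuran-2-yl)decyl]magnesium bromide | CCCc1oc(CCCCCCCCCC[Mg]Br)c(C)c1C | intermediate
15 | N-chloromagnesio derivative of 2-acetamido-N-methoxy-N-methylacetamide | CC(=O)N([Mg]Cl)CC(=O)N(C)OC | intermediate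
16 | N-[12-(3,4-dimethyl-5-propylfuran-2-yl)-2-oxododecyl]acetamide | CCCc1oc(CCCCCCCCCCC(=O)CNC(C)=O)c(C)c1C | intermediate
17 | N-[1-(dimethylamino)-13-(3,4-dimethyl-5-propylfuran-2-yl)-3-oxotridec-1-en-2-yl]acetamide (alkene geometry not assigned) | CCCc1oc(CCCCCCCCCCC(=O)C(NC(C)=O)=CN(C)C)c(C)c1C | intermediate
18 | N-[13-(3,4-dimethyl-5-propylfuran-2-yl)-1-hydroxy-3-oxotridec-1-en-2-yl]acetamide (enol, geometry not assigned) | CCCc1oc(CCCCCCCCCCC(=O)C(NC(C)=O)=CO)c(C)c1C | intermediate
19 | benzyl alcohol | OCc1ccccc1 | starting material
20 | N-[1-(benzyloxy)-13-(3,4-dimethyl-5-propylfuran-2-yl)-3-oxotridec-1-en-2-yl]acetamide (E/Z mixture) | CCCc1oc(CCCCCCCCCCC(=O)C(NC(C)=O)=COCc2ccccc2)c(C)c1C | intermediate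
21 | N-[(2S)-1-(benzyloxy)-13-(3,4-dimethyl-5-propylfuran-2-yl)-3-oxotridecan-2-yl]acetamide | CCCc1oc(CCCCCCCCCCC(=O)[C@H](COCc2ccccc2)NC(C)=O)c(C)c1C | intermediate
22 | N-[(2S)-13-(3,4-dimethyl-5-propylfuran-2-yl)-1-hydroxy-3-oxotridecan-2-yl]acetamide | CCCc1oc(CCCCCCCCCCC(=O)[C@H](CO)NC(C)=O)c(C)c1C | target

**Step count**

Total: 11 steps. Longest linear sequence: 10 steps (steps 1–4 and 6–11, from 1); step 5 is the only step on the side branch.

**Steps most likely to fail**

Step 7. The condensation may lose site selectivity, attacking the C4 methylene or both methylenes. The fallback introduces C1 before the ketone exists, where only one methylene is present. It sets out from 13: condensation with tert-butoxybis(dimethylamino)methane (toluene, 90 °C) should give 2-acetamido-3-(dimethylamino)-N-methoxy-N-methylprop-2-enamide F1. Cold 1 M HCl should give the enol 2-acetamido-3-hydroxy-N-methoxy-N-methylprop-2-enamide F2, and Mitsunobu reaction with 19 (PPh3, DIAD, THF) should give 2-acetamido-3-(benzyloxy)-N-methoxy-N-methylprop-2-enamide F3 as an E/Z mixture. Removal of the N–H with i-PrMgCl (THF, −20 °C) gives the N-chloromagnesio derivative of 2-acetamido-3-(benzyloxy)-N-methoxy-N-methylprop-2-enamide F4, whose amidate lowers the electrophilicity of C1 so that 14 should substitute at the acyl carbon. This returns to the route at 20.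

Step 10. Turnover of the donor–acceptor alkene may be slow, the two geometric isomers may be reduced with unequal facial selectivity, or the enantiomeric purity may stay low with either ligand antipode. The fallback takes the stereocentre from L-serine and sets out from 14. N-Boc-O-benzyl-L-serine F5 is coupled with MeNH(OMe)·HCl (EDC·HCl, N-methylmorpholine, CH2Cl2) to give tert-butyl N-[(2S)-3-(benzyloxy)-1-[methoxy(methyl)amino]-1-oxopropan-2-yl]carbamate F6; the carbamate rules out azlactone racemisation on activation. HCl in dioxane gives (2S)-2-amino-3-(benzyloxy)-N-methoxy-N-methylpropanamide hydrochloride F7, and Ac2O/Et3N gives (2S)-2-acetamido-3-(benzyloxy)-N-methoxy-N-methylpropanamide F8. i-PrMgCl then gives the N-chloromagnesio derivative of (2S)-2-acetamido-3-(benzyloxy)-N-methoxy-N-methylpropanamide F9, and addition of 14 returns to the route at 21.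

Step 9. Benzylation may occur at C2 instead of oxygen, or the dehydrating conditions may cyclise the acetamido enol to an oxazole. The fallback sets out from 18 and uses a hard electrophile that alkylates enolate oxygen. Benzyl chloromethyl ether (i-Pr2NEt, CH2Cl2, 0 °C) should give N-[1-[(benzyloxy)methoxy]-13-(3,4-dimethyl-5-propylfuran-2-yl)-3-oxotridec-1-en-2-yl]acetamide F10. Hydrogenation under the conditions of step 10 should give N-[(2S)-1-[(benzyloxy)methoxy]-13-(3,4-dimethyl-5-propylfuran-2-yl)-3-oxotridecan-2-yl]acetamide F11. H2 over Pd(OH)2 on carbon in EtOAc cleaves the benzyl group and the hemiacetal loses formaldehyde, returning to the route at 22.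

**Further compounds**

F1 | step 7 | 2-acetamido-3-(dimethylamino)-N-methoxy-N-methylprop-2-enamide | CON(C)C(=O)C(NC(C)=O)=CN(C)C
F2 | step 7 | 2-acetamido-3-hydroxy-N-methoxy-N-methylprop-2-enamide | CON(C)C(=O)C(NC(C)=O)=CO
F3 | step 7 | 2-acetamido-3-(benzyloxy)-N-methoxy-N-methylprop-2-enamide (E/Z mixture) | CON(C)C(=O)C(NC(C)=O)=COCc1ccccc1
F4 | step 7 | N-chloromagnesio derivative of 2-acetamido-3-(benzyloxy)-N-methoxy-N-methylprop-2-enamide | CON(C)C(=O)C(N([Mg]Cl)C(C)=O)=COCc1ccccc1
F5 | step 10 | N-Boc-O-benzyl-L-serine | CC(C)(C)OC(=O)N[C@@H](COCc1ccccc1)C(=O)O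
F6 | step 10 | tert-butyl N-[(2S)-3-(benzyloxy)-1-[methoxy(methyl)amino]-1-oxopropan-2-yl]carbamate | CC(C)(C)OC(=O)N[C@@H](COCc1ccccc1)C(=O)N(C)OC
F7 | step 10 | (2S)-2-amino-3-(benzyloxy)-N-methoxy-N-methylpropanamide hydrochloride | Cl.N[C@@H](COCc1ccccc1)C(=O)N(C)OC
F8 | step 10 | (2S)-2-acetamido-3-(benzyloxy)-N-methoxy-N-methylpropanamide | CC(=O)N[C@@H](COCc1ccccc1)C(=O)N(C)OC
F9 | step 10 | N-chloromagnesio derivative of (2S)-2-acetamido-3-(benzyloxy)-N-methoxy-N-methylpropanamide | CC(=O)N([Mg]Cl)[C@@H](COCc1ccccc1)C(=O)N(C)OC
F10 | step 9 | N-[1-[(benzyloxy)methoxy]-13-(3,4-dimethyl-5-propylfuran-2-yl)-3-oxotridec-1-en-2-yl]acetamide (E/Z mixture) | CCCc1oc(CCCCCCCCCCC(=O)C(NC(C)=O)=COCOCc2ccccc2)c(C)c1C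
F11 | step 9 | N-[(2S)-1-[(benzyloxy)methoxy]-13-(3,4-dimethyl-5-propylfuran-2-yl)-3-oxotridecan-2-yl]acetamide | CCCc1oc(CCCCCCCCCCC(=O)[C@H](COCOCc2ccccc2)NC(C)=O)c(C)c1C
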